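# The target by closing ring B around a pre-formed depside ester

Numbers 1–17 refer to the compound list after the steps. Ring A carries C1 (acyl carbon attached), C2 (OH), C3 (CHO), C4 (OMe), C5 (H), C6 (Me). Ring B carries C1' (ester oxygen), C2' (Me), C3' (CO2H), C4' (OH), C5' (CHO), C6' (OH).

## Analysis of the target

The target (17) is a depside: two benzene rings joined by a single aryl ester, with no stereocentre, so no configuration has to be set or related. Ring A is a 3-formyl-2-hydroxy-4-methoxy-6-methylbenzoyl unit, and ring B is fully substituted. The sensitive groups are two salicylaldehyde-type formyl groups and a β-resorcylic acid at C3' that decarboxylates readily while ring B is still electron-rich. The depside ester also has a free hydroxyl next to it on C6', to which the aroyl group can migrate under base. The main difficulty is the ester itself: it joins a 2,6-disubstituted benzoic acid to a phenol oxygen flanked by methyl and hydroxyl, and that phenol is one of three similar ring B hydroxyls. The second difficulty is placing two formyl groups, each between two oxygen functions, without formylating the wrong ring or position. The strategy rests on the fact that the C1' oxygen need not be phenolic when the ester is made. C1', C6', C5' and C4' correspond to C4, C3, C2 and C1 of a 4-oxygenated acetoacetate, with all three ring B oxygens already in place. The ester can therefore be formed by SN2 at an sp3 carbon, and ring B can be closed afterwards onto C2' and C3' supplied by a but-2-ynoate.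

## Retrosynthetic reasoning

**17 to 16.** No skeletal bond is cut. The tert-butyl ester, the methoxymethyl ether and the dioxolane of 16 all fall to one acid treatment. The C3' acid is released last, when C5' already carries the deactivating formyl group, so the free β-resorcylic acid never exists on an electron-rich ring.

**16 to 15.** The C5'–CHO bond is cut. C5' is the only unsubstituted carbon of ring B in 15 and lies between two free hydroxyls. A phenoxide-templated formylation can only go there and cannot touch ring A, which has no free phenol in 15. The forward reaction must add one carbon at the aldehyde level under non-acidic conditions, so that the acetal groups and the tert-butyl ester survive.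

**15 to 10 and 12.** The bonds C1'–C2' and C3'–C4' are cut, opening ring B into diene 10 and ynoate 12. Cutting here, and not at the ester, means the two hindered partners are never esterified, and every ring B substituent except the formyl group arrives in its final position. The forward reaction is a cycloaddition followed by loss of the methoxy group with one silyl group from C4' and enolization through the C1' hydrogen. It must place C1' on the methyl-bearing alkyne carbon and must leave the aroyl group on the C1' oxygen.

**10 to 9 to 8.** No skeletal bond is cut. The diene is the bis-silyl dienol ether of β-keto ester 8, made in two enolization and silylation stages: first toward C2 (giving 9), then at the carbon bearing the aroyloxy group (giving 10). The forward steps must silylate on oxygen quickly enough that the carbanion next to the aroyloxy group does not rearrange.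

**8 to 6 and 7.** The alkyl–oxygen bond O–CH2 is cut, not the acyl–oxygen bond. The carboxylate of 6 is an unhindered oxygen nucleophile however crowded its carbonyl carbon is, and the chloride 7 is a primary α-chloroketone. The depside oxygen is thus introduced by SN2 displacement.

**6 back to 1.** Acid 6 comes from ester 5 by hydrolysis. The dioxolane and the methoxymethyl ether of 5 mask the aldehyde and phenol of 3 against hydroxide and the amide base. The C3–CHO bond of 3 is cut back to 2, where C3 is the only free carbon ortho to the one free phenol. The O–CH3 bond of 2 is cut back to commercial 1, whose C2 hydroxyl is deactivated by chelation to the ester.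

**12 to 11.** The tert-butyl–oxygen bond is cut; 12 is the tert-butyl ester of commercial acid 11.

## Alternatives that were turned down

**Alternative 1:** Ring A is built last, on a molecule that already contains ring B and the ester.
- Disconnection and key step: ring A is opened at C3–C4 and C5–C6. The ring B aryl pyrone ester A2 reacts with the ketene acetal A3 in an inverse-demand cycloaddition. The adduct extrudes its lactone bridge and one alkoxy group to give the benzoate A1.
- For it: the ester would be made from a pyrone carboxylic acid, which is less hindered than a 2,6-disubstituted benzoic acid. The 4-methoxy and 2-benzyloxy groups of ring A are differentiated automatically. On this last point it is at least as good as the chosen route, which needs a selective O-methylation, though an easy one.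
- Against it: A1 has neither formyl group. Ring A would have to be formylated at C3 between two oxygens in competition with C5, while ring B competes as well. Ring B, with its three differentiated oxygens and free C1' phenol, would have to be made separately and still acylated on its flanked oxygen. Four benzyl groups would have to be hydrogenolysed beside two aldehydes.
- Comparison: the chosen route fixes the ring A aldehyde early, at a position with no alternative, and needs only one late formylation, again at a position with no alternative.

**Alternative 2:** Ring A is folded biomimetically from an acyclic chain.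
- Disconnection and key step: the ring A bond C1–C6 is cut. The triketo ester A5 would cyclize by aldol attack of its C2 carbanion on the C7 ketone, then dehydrate and enolize to the aryl orsellinate A4.
- For it: ring A is made in one operation without protecting groups on it. In bonds formed per step this is stronger than the chosen route.
- Against it: A5 is an aryl ester of a poly-β-keto acid. The aryloxide of ring B is a good leaving group, so lactonization to a hydroxypyrone or a Claisen-type C-acylation would expel ring B and destroy the link the synthesis is meant to carry. Making A5 also requires acylating the hindered ring B phenol. A4 would still need selective 4-O-methylation, an ambiguous formylation of ring A and a formylation of ring B.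
- Comparison: in the chosen route the ester present during ring construction is a di-ortho-substituted benzoate, which is inert to the conditions, and ring A is complete before the rings are joined.

**Alternative 3:** Ring B is built as a cyclohexane-1,3-dione and aromatized later.
- Disconnection and key step: the bonds C2'–C3' and C4'–C5' are cut. The malonate A8 would add to the β-carbon of the acyloxy enone A7, and the methyl ketone would then condense onto one malonate ester to give the dione A6.
- For it: like the chosen route it attaches the ester oxygen to a non-aromatic carbon and carries ring A in complete. It uses plain enolate chemistry and no moisture-sensitive silyl dienes, which makes it operationally more robust on that point.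
- Against it: A6 needs a dehydrogenation to become aromatic, yet simple elimination of the aroate from C1' aromatizes the ring without any oxidant. That easier path gives a ring B that has lost the depside oxygen. The basic conditions also invite acyl transfer in A7, and condensation onto a tert-butyl ester is slow.
- Comparison: the chosen route reaches the aromatic oxidation level directly, because the alkyne and the leaving group on C4' supply it. The C1' hydrogen is used only for the final enolization, so the aroyloxy group has no reason to leave.

Key step: step 10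

Assumption: 9 and 10 are drawn as the geometric isomers expected to predominate. An E/Z mixture of 9 serves equally, because its double bond becomes the central single bond of 10, and the geometry of 10 is erased when ring B becomes aromatic.

## Route

Step 1
Reactants: 1 methyl 2,4-dihydroxy-6-methylbenzoate (methyl orsellinate)
Product: 2 methyl 2-hydroxy-4-methoxy-6-methylbenzoate
Conditions: MeI (1.1 equiv), K2CO3, acetone, reflux
Reagents that add atoms: iodomethane, CI
Why: Williamson etherification; the C2 hydroxyl is chelated to the ester carbonyl and is much less acidic and nucleophilic, so one equivalent of iodomethane should alkylate only the C4 hydroxyl.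

Step 2
Reactants: 2 methyl 2-hydroxy-4-methoxy-6-methylbenzoate
Product: 3 methyl 3-formyl-2-hydroxy-4-methoxy-6-methylbenzoate
Conditions: MgCl2, Et3N, (CH2O)n, MeCN, reflux; then 1 M HCl
Reagents that add atoms: paraformaldehyde (formaldehyde), C=O
Why: Magnesium-phenoxide-directed ortho-formylation (formaldehyde is delivered inside the magnesium chelate, then hydride passes to a second formaldehyde); C3 is the only free carbon ortho to the phenol and is further activated by the ortho methoxy and para methyl groups, so C5 should not react.

Step 3
Reactants: 3 methyl 3-formyl-2-hydroxy-4-methoxy-6-methylbenzoate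
Product: 4 methyl 3-formyl-4-methoxy-2-(methoxymethoxy)-6-methylbenzoate
Conditions: NaH, MOMCl, DMF, 0 °C to rt
Reagents that add atoms: chloromethyl methyl ether, COCCl
Why: O-alkylation of the sodium phenoxide (Williamson type); full deprotonation is used because the phenol is chelated between two carbonyl groups, and neither the aldehyde nor the ester has an acidic hydrogen.

Step 4
Reactants: 4 methyl 3-formyl-4-methoxy-2-(methoxymethoxy)-6-methylbenzoate
Product: 5 methyl 3-(1,3-dioxolan-2-yl)-4-methoxy-2-(methoxymethoxy)-6-methylbenzoate
Conditions: Me3SiOCH2CH2OSiMe3, Me3SiOTf (cat.), CH2Cl2, −78 to −40 °C; then pyridine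
Reagents that add atoms: 1,2-bis(trimethylsilyloxy)ethane, C[Si](C)(C)OCCO[Si](C)(C)C
Why: Aprotic acetalization by silyl transfer, driven by formation of the disiloxane; at −78 °C with catalytic silyl triflate the aryl methoxymethyl ether should not ionize, which a hot protic acetalization would risk.

Step 5
Reactants: 5 methyl 3-(1,3-dioxolan-2-yl)-4-methoxy-2-(methoxymethoxy)-6-methylbenzoate
Product: 6 3-(1,3-dioxolan-2-yl)-4-methoxy-2-(methoxymethoxy)-6-methylbenzoic acid
Conditions: KOH, DMSO–H2O, 85 °C; then KHSO4 (aq), 0 °C, pH 4
Reagents that add atoms: potassium hydroxide, [K+].[OH-]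
Why: Saponification of a di-ortho-substituted methyl benzoate needs hot hydroxide in a dipolar solvent; both acetal-type groups are inert to base, the masked aldehyde cannot undergo a Cannizzaro reaction, and cold acidification to pH 4 should free the acid without hydrolysing them.

Step 6
Reactants: 6 3-(1,3-dioxolan-2-yl)-4-methoxy-2-(methoxymethoxy)-6-methylbenzoic acid; 7 methyl 4-chloro-3-oxobutanoate (methyl 4-chloroacetoacetate)
Product: 8 methyl 4-{[3-(1,3-dioxolan-2-yl)-4-methoxy-2-(methoxymethoxy)-6-methylbenzoyl]oxy}-3-oxobutanoate
Conditions: Cs2CO3 (0.5 equiv), DMF, rt; then 7, NaI (cat.), rt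
Reagents that add atoms: none
Why: SN2 displacement of the α-chloroketone chloride by the cesium carboxylate with iodide catalysis (Finkelstein activation); the ester bond forms between oxygen and an sp3 carbon, so crowding at the acyl carbon does not matter, and with half an equivalent of carbonate no base remains that would enolize the β-keto ester to a significant extent.

Step 7
Reactants: 8 methyl 4-{[3-(1,3-dioxolan-2-yl)-4-methoxy-2-(methoxymethoxy)-6-methylbenzoyl]oxy}-3-oxobutanoate
Product: 9 methyl (2Z)-4-{[3-(1,3-dioxolan-2-yl)-4-methoxy-2-(methoxymethoxy)-6-methylbenzoyl]oxy}-3-(trimethylsilyloxy)but-2-enoate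
Conditions: Me3SiCl, Et3N, PhMe, rt; filtered and concentrated under argon
Reagents that add atoms: chlorotrimethylsilane, C[Si](C)(C)Cl
Why: Soft enolization and O-silylation of a β-keto ester; enolization goes toward C2 between the two carbonyl groups and gives the conjugated 3-silyloxy enoate, while the aryl ester and the acetals are inert to amine and silyl chloride.

Step 8
Reactants: 9 methyl (2Z)-4-{[3-(1,3-dioxolan-2-yl)-4-methoxy-2-(methoxymethoxy)-6-methylbenzoyl]oxy}-3-(trimethylsilyloxy)but-2-enoate
Product: 10 (1Z,3Z)-4-methoxy-2,4-bis(trimethylsilyloxy)buta-1,3-dien-1-yl 3-(1,3-dioxolan-2-yl)-4-methoxy-2-(methoxymethoxy)-6-methylbenzoate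
Conditions: LiN(i-Pr)2 (1.05 equiv), THF, −78 °C; then Me3SiCl, −78 to 0 °C; used crude
Reagents that add atoms: chlorotrimethylsilane, C[Si](C)(C)Cl
Why: γ-Deprotonation of the 3-silyloxy enoate gives an ester dienolate that is silylated on oxygen to the ketene silyl acetal, the standard second stage of bis-silyl dienol ether formation from β-keto esters; low temperature, exact stoichiometry and immediate silylation should keep the hindered aroyl group on oxygen, and the acyloxy group is expected cis to the neighbouring silyloxy group, that is pointing outward on the diene.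

Step 9
Reactants: 11 but-2-ynoic acid
Product: 12 tert-butyl but-2-ynoate
Conditions: Cl3CC(=NH)OC(CH3)3, BF3·OEt2 (cat.), CH2Cl2–cyclohexane, rt
Reagents that add atoms: tert-butyl 2,2,2-trichloroacetimidate, CC(C)(C)OC(=N)C(Cl)(Cl)Cl
Why: Acid-catalysed tert-butylation of a carboxylic acid by the trichloroacetimidate (transfer of a tert-butyl cation); no base is present that could isomerize the ynoate to the allenoate.

Step 10
Reactants: 10 (1Z,3Z)-4-methoxy-2,4-bis(trimethylsilyloxy)buta-1,3-dien-1-yl 3-(1,3-dioxolan-2-yl)-4-methoxy-2-(methoxymethoxy)-6-methylbenzoate; 12 tert-butyl but-2-ynoate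
Product: 15 tert-butyl 3-{[3-(1,3-dioxolan-2-yl)-4-methoxy-2-(methoxymethoxy)-6-methylbenzoyl]oxy}-4,6-dihydroxy-2-methylbenzoate, via cyclohexa-1,4-diene cycloadduct 13 (not isolated), via aryl trimethylsilyl ether 14 (not isolated)
Conditions: 12 (3 equiv), PhMe, 110–120 °C, sealed tube; then MeOH, AcOH (cat.), rt
Reagents that add atoms: none
Why: Diels–Alder cycloaromatization: the ketene acetal at C4' and the silyloxy group at C6' make C1' the nucleophilic terminus of 10, which bonds to the methyl-bearing β-carbon of 12 while C4' bonds to the α-carbon, in a concerted asynchronous [4+2] addition or, at the stepwise limit, a Mukaiyama–Michael addition followed by collapse of the allenolate carbon onto the oxocarbenium carbon. The closest known reaction type is the thermal cycloaddition of 1-alkoxy-1,3-bis(silyloxy)butadienes and 1,1-dialkoxy-3-silyloxybutadienes with alk-2-ynoates, which gives 6-alkyl-2,4-dihydroxybenzoates in the same orientation; the new element is the aroyloxy group on the diene terminus. Ring B closes as a six-membered carbocycle in this [4+2] mode, and both new bonds (C1'–C2' and C3'–C4') are made in the one operation. Cycloadduct 13 has no hydrogen on C4', so it can aromatize only by losing the methoxy group with one silyl group; the resulting dienone enolizes through the C1' hydrogen to phenol 14, which keeps the aroyloxy group, and methanolysis of the remaining aryl silyl ether gives 15. The two sp3 centres of 13 are transient and disappear on aromatization, so no stereocentre has to be controlled. The step needs regioselectivity (C1' to the β-carbon), which the matched polarity of diene and ynoate should secure, and retention of the ester on the C1' oxygen, which the di-ortho-substituted aroyl carbonyl, the outward position of the acyloxy group and the neutral, base-free conditions should secure.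

Step 11
Reactants: 15 tert-butyl 3-{[3-(1,3-dioxolan-2-yl)-4-methoxy-2-(methoxymethoxy)-6-methylbenzoyl]oxy}-4,6-dihydroxy-2-methylbenzoate
Product: 16 tert-butyl 3-{[3-(1,3-dioxolan-2-yl)-4-methoxy-2-(methoxymethoxy)-6-methylbenzoyl]oxy}-5-formyl-4,6-dihydroxy-2-methylbenzoate
Conditions: MgCl2, Et3N, (CH2O)n, THF, 65 °C; then cold aq. NH4Cl
Reagents that add atoms: paraformaldehyde (formaldehyde), C=O
Why: Magnesium-phenoxide-directed ortho-formylation; C5' is the only free carbon of ring B and is ortho to both phenoxides, ring A has no free phenol and so cannot enter the templated pathway, and the acetals and tert-butyl ester are base-stable. The aroyl group should stay on the C1' oxygen because that leaves the more acidic, ester-conjugated C6' phenol free and because the hindered carbonyl resists attack.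

Step 12
Reactants: 16 tert-butyl 3-{[3-(1,3-dioxolan-2-yl)-4-methoxy-2-(methoxymethoxy)-6-methylbenzoyl]oxy}-5-formyl-4,6-dihydroxy-2-methylbenzoate
Product: 17 5-formyl-3-[(3-formyl-2-hydroxy-4-methoxy-6-methylbenzoyl)oxy]-4,6-dihydroxy-2-methylbenzoic acid
Conditions: CF3CO2H–CH2Cl2–H2O, 0 °C to rt
Reagents that add atoms: water, O
Why: Acidolysis of the tert-butyl ester (loss of the tert-butyl cation as the alkene) together with acetal hydrolysis of the methoxymethyl ether and the dioxolane; the hindered depside ester is stable to acid, and with the C5' formyl group in place ring B is deactivated toward protodecarboxylation and toward capture of the cationic fragments released.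

## Compound list

1 | methyl 2,4-dihydroxy-6-methylbenzoate (methyl orsellinate) | COC(=O)c1c(C)cc(O)cc1O | starting material
2 | methyl 2-hydroxy-4-methoxy-6-methylbenzoate | COC(=O)c1c(C)cc(OC)cc1O | intermediate
3 | methyl 3-formyl-2-hydroxy-4-methoxy-6-methylbenzoate | COC(=O)c1c(C)cc(OC)c(C=O)c1O | intermediate
4 | methyl 3-formyl-4-methoxy-2-(methoxymethoxy)-6-methylbenzoate | COCOc1c(C=O)c(OC)cc(C)c1C(=O)OC | intermediate
5 | methyl 3-(1,3-dioxolan-2-yl)-4-methoxy-2-(methoxymethoxy)-6-methylbenzoate | COCOc1c(C2OCCO2)c(OC)cc(C)c1C(=O)OC | intermediate
6 | 3-(1,3-dioxolan-2-yl)-4-methoxy-2-(methoxymethoxy)-6-methylbenzoic acid | COCOc1c(C2OCCO2)c(OC)cc(C)c1C(=O)O | intermediate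
7 | methyl 4-chloro-3-oxobutanoate | COC(=O)CC(=O)CCl | starting material
8 | methyl 4-{[3-(1,3-dioxolan-2-yl)-4-methoxy-2-(methoxymethoxy)-6-methylbenzoyl]oxy}-3-oxobutanoate | COCOc1c(C2OCCO2)c(OC)cc(C)c1C(=O)OCC(=O)CC(=O)OC | intermediate
9 | methyl (2Z)-4-{[3-(1,3-dioxolan-2-yl)-4-methoxy-2-(methoxymethoxy)-6-methylbenzoyl]oxy}-3-(trimethylsilyloxy)but-2-enoate | COCOc1c(C2OCCO2)c(OC)cc(C)c1C(=O)OC/C(O[Si](C)(C)C)=C/C(=O)OC | intermediate
10 | (1Z,3Z)-4-methoxy-2,4-bis(trimethylsilyloxy)buta-1,3-dien-1-yl 3-(1,3-dioxolan-2-yl)-4-methoxy-2-(methoxymethoxy)-6-methylbenzoate | CO/C(O[Si](C)(C)C)=C/C(O[Si](C)(C)C)=C/OC(=O)c1c(C)cc(OC)c(C2OCCO2)c1OCOC | intermediate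
11 | but-2-ynoic acid | CC#CC(=O)O | starting material
12 | tert-butyl but-2-ynoate | CC#CC(=O)OC(C)(C)C | intermediate
13 | tert-butyl 3-{[3-(1,3-dioxolan-2-yl)-4-methoxy-2-(methoxymethoxy)-6-methylbenzoyl]oxy}-6-methoxy-2-methyl-4,6-bis(trimethylsilyloxy)cyclohexa-1,4-diene-1-carboxylate (diastereomer mixture, both sp3 centres lost on aromatization) | COCOc1c(C2OCCO2)c(OC)cc(C)c1C(=O)OC1C(C)=C(C(=O)OC(C)(C)C)C(OC)(O[Si](C)(C)C)C=C1O[Si](C)(C)C | intermediate
14 | tert-butyl 3-{[3-(1,3-dioxolan-2-yl)-4-methoxy-2-(methoxymethoxy)-6-methylbenzoyl]oxy}-6-hydroxy-2-methyl-4-(trimethylsilyloxy)benzoate | COCOc1c(C2OCCO2)c(OC)cc(C)c1C(=O)Oc1c(C)c(C(=O)OC(C)(C)C)c(O)cc1O[Si](C)(C)C | intermediate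
15 | tert-butyl 3-{[3-(1,3-dioxolan-2-yl)-4-methoxy-2-(methoxymethoxy)-6-methylbenzoyl]oxy}-4,6-dihydroxy-2-methylbenzoate | COCOc1c(C3OCCO3)c(OC)cc(C)c1C(=O)Oc2c(C)c(C(=O)OC(C)(C)C)c(O)cc2O | intermediate
16 | tert-butyl 3-{[3-(1,3-dioxolan-2-yl)-4-methoxy-2-(methoxymethoxy)-6-methylbenzoyl]oxy}-5-formyl-4,6-dihydroxy-2-methylbenzoate | COCOc1c(C3OCCO3)c(OC)cc(C)c1C(=O)Oc2c(C)c(C(=O)OC(C)(C)C)c(O)c(C=O)c2O | intermediate
17 | 5-formyl-3-[(3-formyl-2-hydroxy-4-methoxy-6-methylbenzoyl)oxy]-4,6-dihydroxy-2-methylbenzoic acid | COc1cc(C)c(C(=O)Oc2c(C)c(C(=O)O)c(O)c(C=O)c2O)c(O)c1C=O | target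

## Step count and least certain steps

Total: 12 steps. Longest linear sequence: 11 steps (steps 1–8 and 10–12); step 9 is a one-step side branch.

**Step 10 (key step).** The cycloaddition may be too slow. It joins an internal ynoate bearing a β-methyl group to a diene terminus carrying the bulky aroyloxy group, whose weak donor effect also works against the polarization of the diene. At the temperature required, desilylation, silyl or acyl scrambling, or polymerization of 10 could outrun ring formation. The fallback sets out from 10 and returns at 15. Ynoate 12 is replaced by the isomeric allenoate, tert-butyl buta-2,3-dienoate F1, made by Wittig reaction of tert-butyl (triphenylphosphoranylidene)acetate with ketene generated in the flask from acetyl chloride and Et3N. Its central carbon is unhindered and more electrophilic, so 10 should add below 60 °C across the conjugated double bond in the same orientation (C1' to the central carbon, C4' to the α-carbon). This gives the 2-methylidenecyclohexene adduct, tert-butyl 3-{[3-(1,3-dioxolan-2-yl)-4-methoxy-2-(methoxymethoxy)-6-methylbenzoyl]oxy}-6-methoxy-2-methylidene-4,6-bis(trimethylsilyloxy)cyclohex-4-ene-1-carboxylate F2. Loss of the methoxy and silyl groups from C4' and migration of the exocyclic double bond into the ring lead to the same silyl ether 14, and methanolysis gives 15.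

**Step 8.** The carbanion next to the aroyloxy group may react before it is silylated, either by a 1,2-shift of the aroyl group from oxygen to carbon or by proton exchange with the ortho methyl group of ring A, which is flanked by the ester carbonyl. The fallback gives up the aroyloxy diene and uses the known 4-alkoxy member of the diene family; it sets out from 12 and 6 and returns at 16.
- Commercial methyl 4-(benzyloxy)-3-oxobutanoate F3 is silylated (Me3SiCl, Et3N) to methyl (2Z)-4-(benzyloxy)-3-(trimethylsilyloxy)but-2-enoate F4.
- F4 is silylated again (LiN(i-Pr)2, then Me3SiCl) to (1Z,3Z)-4-(benzyloxy)-1-methoxy-1,3-bis(trimethylsilyloxy)buta-1,3-diene F5.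
- F5 and 12 are heated in toluene. The cycloadduct, tert-butyl 3-(benzyloxy)-6-methoxy-2-methyl-4,6-bis(trimethylsilyloxy)cyclohexa-1,4-diene-1-carboxylate F6, aromatizes to tert-butyl 3-(benzyloxy)-6-hydroxy-2-methyl-4-(trimethylsilyloxy)benzoate F7. Methanolysis gives tert-butyl 3-(benzyloxy)-4,6-dihydroxy-2-methylbenzoate F8.
- Formylation as in step 11 (MgCl2, Et3N, (CH2O)n) gives tert-butyl 3-(benzyloxy)-5-formyl-4,6-dihydroxy-2-methylbenzoate F9.
- Brief hydrogenolysis (H2, 10% Pd/C, EtOAc) gives tert-butyl 5-formyl-3,4,6-trihydroxy-2-methylbenzoate F10.
- In F10 only the C3 hydroxyl (C1' of ring B) is not chelated to a carbonyl group. Steglich esterification with acid 6 (DCC, DMAP cat., CH2Cl2) should therefore acylate that oxygen and give 16. The cost is one esterification between hindered partners.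

**Step 6.** The chloride 7 may be consumed by base-induced enolization and self-condensation, or product 8 may cyclize by attack of its active methylene on the new ester (furanone formation), before or after the displacement. The fallback builds the keto ester without an enolizable electrophile; it sets out from 6 and returns at 8.
- The cesium salt of 6 is alkylated with benzyl bromoacetate (DMF) to benzyl 2-{[3-(1,3-dioxolan-2-yl)-4-methoxy-2-(methoxymethoxy)-6-methylbenzoyl]oxy}acetate F11.
- Hydrogenolysis (H2, 10% Pd/C, EtOAc) gives 2-{[3-(1,3-dioxolan-2-yl)-4-methoxy-2-(methoxymethoxy)-6-methylbenzoyl]oxy}acetic acid F12.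
- 1,1'-Carbonyldiimidazole in THF converts F12 into the acyl imidazole, 2-(1H-imidazol-1-yl)-2-oxoethyl 3-(1,3-dioxolan-2-yl)-4-methoxy-2-(methoxymethoxy)-6-methylbenzoate F13.
- Decarboxylative Claisen condensation of F13 with Mg(O2CCH2CO2CH3)2, followed by aq. NH4Cl work-up, gives 8 under nearly neutral conditions.

**Step 11.** Under the basic magnesium conditions the aroyl group may migrate from the C1' oxygen to the neighbouring C6' phenoxide, or the ester-deactivated magnesium bis-phenoxide may be formylated too slowly. The fallback uses electrophilic formylation under acid; it sets out from 15 and returns at 17.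
- HCl in MeOH–THF–H2O at rt removes the dioxolane and the methoxymethyl group (the formaldehyde unit is held as its dimethyl acetal) and keeps the tert-butyl ester. This gives tert-butyl 3-[(3-formyl-2-hydroxy-4-methoxy-6-methylbenzoyl)oxy]-4,6-dihydroxy-2-methylbenzoate F14, in which ring A is deactivated by its free aldehyde.
- Rieche formylation (Cl2CHOMe, TiCl4, CH2Cl2, −20 to 0 °C) at C5' gives tert-butyl 5-formyl-3-[(3-formyl-2-hydroxy-4-methoxy-6-methylbenzoyl)oxy]-4,6-dihydroxy-2-methylbenzoate F15.
- CF3CO2H–CH2Cl2 cleaves the tert-butyl ester to 17. If TiCl4 has already removed the tert-butyl group, the same 17 results directly.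

## Further compounds

F1 | step 10 | tert-butyl buta-2,3-dienoate | C=C=CC(=O)OC(C)(C)C
F2 | step 10 | tert-butyl 3-{[3-(1,3-dioxolan-2-yl)-4-methoxy-2-(methoxymethoxy)-6-methylbenzoyl]oxy}-6-methoxy-2-methylidene-4,6-bis(trimethylsilyloxy)cyclohex-4-ene-1-carboxylate (diastereomer mixture) | COCOc1c(C2OCCO2)c(OC)cc(C)c1C(=O)OC1C(=C)C(C(=O)OC(C)(C)C)C(OC)(O[Si](C)(C)C)C=C1O[Si](C)(C)C
F3 | step 8 | methyl 4-(benzyloxy)-3-oxobutanoate | COC(=O)CC(=O)COCc1ccccc1
F4 | step 8 | methyl (2Z)-4-(benzyloxy)-3-(trimethylsilyloxy)but-2-enoate | COC(=O)/C=C(\O[Si](C)(C)C)COCc1ccccc1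
F5 | step 8 | (1Z,3Z)-4-(benzyloxy)-1-methoxy-1,3-bis(trimethylsilyloxy)buta-1,3-diene | CO/C(O[Si](C)(C)C)=C/C(O[Si](C)(C)C)=C/OCc1ccccc1
F6 | step 8 | tert-butyl 3-(benzyloxy)-6-methoxy-2-methyl-4,6-bis(trimethylsilyloxy)cyclohexa-1,4-diene-1-carboxylate (diastereomer mixture) | CC1=C(C(=O)OC(C)(C)C)C(OC)(O[Si](C)(C)C)C=C(O[Si](C)(C)C)C1OCc1ccccc1
F7 | step 8 | tert-butyl 3-(benzyloxy)-6-hydroxy-2-methyl-4-(trimethylsilyloxy)benzoate | Cc1c(C(=O)OC(C)(C)C)c(O)cc(O[Si](C)(C)C)c1OCc1ccccc1
F8 | step 8 | tert-butyl 3-(benzyloxy)-4,6-dihydroxy-2-methylbenzoate | Cc1c(C(=O)OC(C)(C)C)c(O)cc(O)c1OCc1ccccc1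
F9 | step 8 | tert-butyl 3-(benzyloxy)-5-formyl-4,6-dihydroxy-2-methylbenzoate | Cc1c(C(=O)OC(C)(C)C)c(O)c(C=O)c(O)c1OCc1ccccc1
F10 | step 8 | tert-butyl 5-formyl-3,4,6-trihydroxy-2-methylbenzoate | Cc1c(C(=O)OC(C)(C)C)c(O)c(C=O)c(O)c1O
F11 | step 6 | benzyl 2-{[3-(1,3-dioxolan-2-yl)-4-methoxy-2-(methoxymethoxy)-6-methylbenzoyl]oxy}acetate | COCOc1c(C2OCCO2)c(OC)cc(C)c1C(=O)OCC(=O)OCc1ccccc1
F12 | step 6 | 2-{[3-(1,3-dioxolan-2-yl)-4-methoxy-2-(methoxymethoxy)-6-methylbenzoyl]oxy}acetic acid | COCOc1c(C2OCCO2)c(OC)cc(C)c1C(=O)OCC(=O)O
F13 | step 6 | 2-(1H-imidazol-1-yl)-2-oxoethyl 3-(1,3-dioxolan-2-yl)-4-methoxy-2-(methoxymethoxy)-6-methylbenzoate | COCOc1c(C2OCCO2)c(OC)cc(C)c1C(=O)OCC(=O)n1ccnc1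
F14 | step 11 | tert-butyl 3-[(3-formyl-2-hydroxy-4-methoxy-6-methylbenzoyl)oxy]-4,6-dihydroxy-2-methylbenzoate | COc1cc(C)c(C(=O)Oc2c(C)c(C(=O)OC(C)(C)C)c(O)cc2O)c(O)c1C=O
F15 | step 11 | tert-butyl 5-formyl-3-[(3-formyl-2-hydroxy-4-methoxy-6-methylbenzoyl)oxy]-4,6-dihydroxy-2-methylbenzoate | COc1cc(C)c(C(=O)Oc2c(C)c(C(=O)OC(C)(C)C)c(O)c(C=O)c2O)c(O)c1C=O
A1 | alternative 1 | 3-(benzyloxycarbonyl)-4,6-bis(benzyloxy)-2-methylphenyl 2-(benzyloxy)-4-methoxy-6-methylbenzoate | COc1cc(C)c(C(=O)Oc2c(C)c(C(=O)OCc3ccccc3)c(OCc3ccccc3)cc2OCc2ccccc2)c(OCc2ccccc2)c1
A2 | alternative 1 | 3-(benzyloxycarbonyl)-4,6-bis(benzyloxy)-2-methylphenyl 4-(benzyloxy)-6-methyl-2-oxo-2H-pyran-5-carboxylate | Cc1oc(=O)cc(OCc2ccccc2)c1C(=O)Oc1c(C)c(C(=O)OCc2ccccc2)c(OCc2ccccc2)cc1OCc1ccccc1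
A3 | alternative 1 | 1,1-dimethoxyethene | C=C(OC)OC
A4 | alternative 2 | 3-(tert-butoxycarbonyl)-4,6-bis(methoxymethoxy)-2-methylphenyl 2,4-dihydroxy-6-methylbenzoate | Cc1cc(O)cc(O)c1C(=O)Oc2c(C)c(C(=O)OC(C)(C)C)c(OCOC)cc2OCOC
A5 | alternative 2 | 3-(tert-butoxycarbonyl)-4,6-bis(methoxymethoxy)-2-methylphenyl 3,5,7-trioxooctanoate | CC(=O)CC(=O)CC(=O)CC(=O)Oc1c(C)c(C(=O)OC(C)(C)C)c(OCOC)cc1OCOC
A6 | alternative 3 | tert-butyl 5-{[3-(1,3-dioxolan-2-yl)-4-methoxy-2-(methoxymethoxy)-6-methylbenzoyl]oxy}-6-methyl-2,4-dioxocyclohexane-1-carboxylate (diastereomer mixture) | COCOc1c(C3OCCO3)c(OC)cc(C)c1C(=O)OC2C(C)C(C(=O)OC(C)(C)C)C(=O)CC2=O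
A7 | alternative 3 | 4-oxopent-2-en-3-yl 3-(1,3-dioxolan-2-yl)-4-methoxy-2-(methoxymethoxy)-6-methylbenzoate (alkene geometry not fixed) | CC=C(OC(=O)c1c(C)cc(OC)c(C2OCCO2)c1OCOC)C(C)=O
A8 | alternative 3 | di-tert-butyl propanedioate (di-tert-butyl malonate) | CC(C)(C)OC(=O)CC(=O)OC(C)(C)C
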